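Readings and results are calculated from invented constants.

Monday's flask reads 51% of its substrate as target at 20.0 h, more than Friday's 37% at the same time and temperature, but the two differ in substrate and in impurity together.

common to all: free catalyst 1.5 mM
- Sunday's: substrate 3.6 mM; partner 15 mM; protic impurity 5 mM; temperature 65 °C; run made earlier
- Monday's: substrate 5.5 mM; partner 15 mM; protic impurity 5 mM; temperature 80 °C; run made earlier
- Saturday's: substrate 11 mM; partner 15 mM; protic impurity 5 mM; temperature 65 °C; run made earlier
- Friday's: substrate 10 mM; partner 15 mM; protic impurity 7 mM; temperature 80 °C; run made earlier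
- dawn: substrate 10 mM; partner 15.0 mM; protic impurity 5.00 mM; temperature 80 °C; time 20 h
- noon: substrate 3.0 mM; partner 15.0 mM; protic impurity 8.00 mM; temperature 80 °C; time 20 h
- spring: substrate 3.0 mM; partner 15.0 mM; protic impurity 5.00 mM; temperature 80 °C; time 20 h
- autumn: substrate 10 mM; partner 15.0 mM; protic impurity 8.00 mM; temperature 80 °C; time 20 h

| run | time / h | target / % |
|---|---|---|
| Sunday's | 8.00 | 46 |
| Sunday's | 15.0 | 61 |
| Sunday's | 25.0 | 67 |
| Sunday's | 30.0 | 68 |
| Sunday's | 40.0 | 65 |
| Monday's | 1.50 | 25 |
| Monday's | 3.00 | 36 |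
| Monday's | 6.00 | 44 |
| Monday's | 10.0 | 48 |
| Monday's | 20.0 | 51 |
| Saturday's | 8.00 | 32 |
| Saturday's | 15.0 | 43 |
| Saturday's | 25.0 | 50 |
| Saturday's | 30.0 | 54 |
| Saturday's | 40.0 | 56 |
| Friday's | 4.00 | 29 |
| Friday's | 8.00 | 34 |
| Friday's | 12.0 | 40 |
| Friday's | 15.0 | 39 |
| Friday's | 20.0 | 37 |

(standard deviation of a reading: 1.5 percentage points)



- the flasks put in order of amount of target, in percent of the substrate charged, best first, at 20 h (dawn / noon / spring / autumn)
- the amount of target, in percent of the substrate charged of the flask you put first, at 20 h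
- the amount of target, in percent of the substrate charged of the flask you put last, at 20 h

I fold those charges into one number. I assume that the impurity destroys partner one for one, and I define the usable ratio as (c_partner − c_impurity)/c_substrate, the partner still able to work per substrate charged; for noon it is 2.33. Monday's ratio is 1.82 and Friday's is 0.800, so the yield at 20.0 h climbs by 14 percentage points per unit of ratio.

Is one number enough? At 65 °C, Sunday's ratio of 2.78 reads 67% at 25.0 h, and Saturday's 0.909 reads 50%. The direction holds, but the slope at 25.0 h is 9.1 points per unit, so I carry no slope from 65 °C to 80 °C; two runs at each temperature give one slope each and no test of a straight line.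

On the 80 °C line, autumn at 0.700 gives 35.6%, dawn at 1.00 gives 39.7%, and noon gives 58.1%. Spring's 3.33 lies above every run, so I commit only to spring first, between 58.1% and Sunday's 68%.

The forecast gives spring > noon > dawn > autumn, with 59% on top (54% to 64%) and 33% at the bottom (28% to 37%), on the ground that “impurity lowers yield and seems to destroy target”. Its noon of about 46 differs from my 58.1%.

The flasks give noon > spring > dawn > autumn: noon 61.3%, spring 53.6%, dawn 40.1%, autumn 36.3%.

    partner + free catalyst ⇌ catalyst intermediate A (K = 5000 M⁻¹, k = 0.0690 M⁻¹ s⁻¹, Ea = 48.0 kJ mol⁻¹, ΔH = −6.00 kJ mol⁻¹)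
    substrate + catalyst intermediate A ⇌ catalyst intermediate B (K = 640 M⁻¹, k = 0.180 M⁻¹ s⁻¹, Ea = 64.0 kJ mol⁻¹, ΔH = −24.0 kJ mol⁻¹)
    catalyst intermediate B ⇌ free catalyst + target (K = 0.0270 M, k = 0.00260 s⁻¹, Ea = 114 kJ mol⁻¹, ΔH = −66.0 kJ mol⁻¹)
    partner + catalyst intermediate A → spent catalyst A (k = 0.0290 M⁻¹ s⁻¹, Ea = 75.0 kJ mol⁻¹)
    partner + protic impurity → quenched reagent (k = 0.130 M⁻¹ s⁻¹, Ea = 44.0 kJ mol⁻¹)
    free catalyst → spent catalyst B (k = 8.60 × 10⁻⁵ s⁻¹, Ea = 103 kJ mol⁻¹)
    (constants at 80 °C)

In noon at 0.120 h, the quench uses partner 7.4 times as fast as the forward capture by free catalyst, and after 2.00 h it has 99.7% of its turnover up to 20 h behind it. The impurity, limiting reagent of that step, ends at 0%. Noon at ratio 2.33 gives 61.3%, spring at 3.33 gives 53.6%, and noon's neighbour charged with 38 mM of partner, at ratio 10.0, gives 24.3%.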